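The numbers were drawn at random within sensible limits.

The meeting began at the far end of the run, with what a flask can hold once its reagent is used, and then came back to the reading at 12 min.

- north: substrate 0.10 M; reagent 0.110 M; time 12 min
- north-east: substrate 0.10 M; reagent 0.170 M; time 12 min

- which of these there is most of at the end, counted by the substrate in it, north (intermediate A / target / substrate / intermediate B)
- which of these there is most of at the end, counted by the substrate in it, north-east (intermediate A / target / substrate / intermediate B)
- the largest of these amounts at the end, in percent of the substrate charged, north
- the largest of these amounts at the end, in percent of the substrate charged, north-east

    substrate + reagent → intermediate A (k1 = 0.026 /M/s)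
    substrate ⇌ intermediate B (K2 = 0.48, k2 = 0.0010 /s)
    intermediate A ⇌ intermediate C (K3 = 1.1, k3 = 0.0011 /s)
    reagent + intermediate A → target (k4 = 0.17 /M/s)
    intermediate C ⇌ intermediate D (K5 = 1.4, k5 = 0.0031 /s)

I, taking the minutes, argued that each target costs two reagents: one when substrate passes into intermediate A, a second when intermediate A meets reagent. North is charged 1.10 reagents per substrate, and at two reagents per target that pays for 55.0% of the charge as target: the reagent ceiling. North-east has a ceiling of 85.0%. Each flask falls short of two per substrate, which makes reagent the limiting reagent.

A colleague objected that intermediate A might leak to intermediate C instead. I answered that with reagent as charged in north, the second reagent step runs 17.0 times the forward rate of the leak. The cost of two stood. But a ceiling has no clock. I committed to target below 55.0% in north and below 85.0% in north-east at 12 min, and to no closer figure.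

The forecast was then read: target on top in north at 41%, target on top in north-east at 62%. It reasoned that “nearly every target costs two reagents”. Its figures lay under my ceilings.

The flasks gave target at 41.1% in north and target at 61.4% in north-east, so the forecast stood, with north's target 8.1 percentage points ahead of substrate.

Neither flask is at rest at 12 min: north keeps 17% of its reagent and north-east 24%. At 120 min, target reaches 49.8% in north and 81.6% in north-east, a further 8.7 points and 20 points. Both remain under their ceilings. North then has 0% of its reagent, with 26.9% of its substrate still unreacted. Its gap to the ceiling, 5.2 points, is half of the 10.5% standing in intermediates A, C and D, which have each taken one reagent.

Take the neighbour flask that is north with 0.028 M of reagent: its ceiling is 14.0%. The computed flask holds 7.33% target at 12.0 min, half of that ceiling, with 13% of its reagent left.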